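## Structural features

The target is a trans-fused hydroazulene: a cyclopentane and a cycloheptane share the C3a–C8a bond, with H3a and H8a on opposite faces. The five-membered ring carries a trisubstituted epoxide across C1–C2 (methyl on C2). The seven-membered ring carries the isopropyl group at C4, the 4-hydroxybenzoate at C5 and a tertiary methyl carbinol at C7. Six of the seven stereocentres are contiguous (C2, C1, C8a, C3a, C4, C5); C7 is isolated between the methylenes C6 and C8. H3a, the isopropyl group, the epoxide oxygen and the C7 hydroxyl lie on one face (β), and H8a, the C5 oxygen and both ring methyls on the other (α). The fragile groups are the epoxide (acid, or β-elimination if a carbonyl sits at C8), the aryl ester with its free phenol, and the tertiary alcohol. The real difficulties are the seven-membered ring, the trans fusion, the remote quaternary carbinol and the epoxide face. The key step uses the fact that the fusion bond C3a–C8a can arise by a 1,2-shift of C3a from C8 to C8a. The cycloheptane is then a ring-enlarged cyclohexane C3a–C4–C5–C6–C7–C8 whose stereocentres can be set under chair control, and the C1–C2 unit comes from an ethynyl group on C8.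

## Logic of the disconnections

24 ⇒ 23. The O–acetyl bond of the phenol is cut last in the forward sense. A free phenol would compete in the carbodiimide acylation and is best kept away from the peroxide step. The forward step must cleave an aryl acetate without touching the secondary benzoate or the epoxide.

23 ⇒ 22. The two C–O bonds of the epoxide (C1–O, C2–O) are cut. The epoxide is the most sensitive group and lies syn to the C7 hydroxyl, so that hydroxyl can deliver the oxygen. Two stereocentres disappear. The forward step must put oxygen on the β face, against the steric preference of the alkene.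

22 ⇒ 20 + 21. The acyl–oxygen bond at C5 is cut, which removes the aromatic part as a purchased acid. The forward step must acylate the secondary C5 hydroxyl and leave the tertiary C7 hydroxyl alone.

20 ⇒ 19. The two O–Si bonds are restored. Silyl ethers at C5 and C7 carry both oxygens through the organometallic, Lewis acid, electron-transfer and radical steps. One fluoride treatment must remove both.

19 ⇒ 18 ⇒ 17 ⇒ 16. Oxygen is put back on C8 (thiocarbonyl ester, alcohol, ketone). A C8 carbonyl is what the ring enlargement delivers and what allows hydrogen to be placed on C8a. The forward sequence must delete this oxygen without moving the C1=C2 bond or disturbing C8a.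

16 ⇒ 14 (through 15). The C8a–H bond is cut, the alkene is moved into conjugation (C8a=C1) and a methoxy group is restored at C2. This leads to the direct product of the ring enlargement. The forward step must eliminate the methoxy group reductively in preference to the C7–O bond and must protonate C8a on the α face.

14 ⇒ 13. The bonds C1–C2 and C3a–C8a are cut and C3a–C8 is rejoined. Both rings of the bicycle collapse to one cyclohexane carrying an ethynyl silyl ether at C8 and a ketal side chain at C3a. The forward step needs the ethynyl group cis to the side chain, exclusive migration of C3a, and silyl ethers that survive the Lewis acid.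

13 ⇒ 12 ⇒ 10 + 11. The O–Si bonds at C7 and C8 and then the C8–C8a bond are cut. This leaves a cyclohexanone and a two-carbon nucleophile. The forward addition must be axial, anti to the C7 oxygen.

10 ⇒ 8 ⇒ 5. The C7–O bond and then the C7–CH3 bond are cut. Both are made from enolates of a conformationally fixed cyclohexanone, where regiochemistry (away from the crowded C3a) and facial selectivity (axial attack) are predictable.

5 ⇒ 4 ⇒ 1 + 2. The ketal is taken back to the enol ether, and then the C3a–C3 bond and the bond from C4 to the isopropyl group are cut. This leaves a cyclohexenone with a single stereocentre. The forward step must add the isopropyl nucleophile anti to the C5 silyloxy group and alkylate the enolate anti to the new isopropyl group.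

## Other disconnections considered

Alternative 1: The C5–C6 bond is cut. In the forward step Me2AlCl would activate the aldehyde of the cyclopentenone A2, and a type 2 carbonyl-ene reaction with the methallyl group would close the seven-membered ring to give the hydroxy enone A1. In its favour, the ring closure creates the C5 carbinol directly in the oxidation state of the ester, there is no C8 oxygen to delete, and the exocyclic methylene at C7 is a direct precursor of the methyl carbinol. The trans ring fusion would come from vicinal functionalisation of a cyclopentenone and can be corrected by equilibration next to the C1 ketone; on this point the alternative is better than the chosen plan, which relies on a kinetic protonation. Its step economy should be equal or better. Against it, C4 is an open-chain stereocentre α to an aldehyde and is exposed to epimerisation under the Lewis acid. The C5 configuration rests on the rotamer adopted in a seven-membered ene transition state. C7 must later be set by face-selective hydration of a methylene group on a flexible ring that also holds the C1–C2 alkene. The chosen plan sets C3a, C4, C5 and C7 on a chair before any medium ring exists. Mechanistically, a concerted ene process is milder than a cationic cascade, but seven-membered ene closures are less reliable than the 1,2-shift that drives the chosen step.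

Alternative 2: The C3–C3a bond is cut. In the forward step FeCl3 would convert the cross-conjugated silyl dienone A4 into a pentadienyl cation, whose conrotatory closure and loss of silicon would give the hydroazulenone A3 with the alkene fixed at C2=C3. In its favour, the C7 carbinol comes from linalool and needs no enolate oxidation; this is better than the chosen plan. The C5 and C7 oxygens are in place before the bicycle forms, and the ring fusion can be equilibrated α to the C1 ketone, which is equal or better. Against it, the sense of conrotation, and with it C3a relative to C4, depends on torquoselectivity induced by the neighbouring C4 centre and is not assured. The cycloheptene A4 with its C4, C5 and C7 stereocentres needs its own ring closure and stereocontrol. The enone must afterwards be transposed to the C1–C2 position. Structurally the order of ring construction is reversed (seven-membered ring first). Step economy should be comparable. Relaying stereochemistry by additions to a six-membered ring, as in the chosen plan, is the more secure way to fix the C3a–C4–C5 array.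

Alternative 3: The C3a–C8a and C4–C5 bonds are cut as a [2+2] pair, with a later scission of C8a–C5. In the forward step irradiation of the β-acetoxy enone A6 would give a cyclobutane, and K2CO3 in methanol would open it by retro-aldol cleavage to the hydroazulene-1,5-dione A5. In its favour, two C–C bonds and both rings form in one photochemical operation, and both carbonyls sit where the target is functionalised, so nothing has to be deleted; this is better than the chosen plan. C7 is present from the start, and C8a and C4 are each α to a ketone and can be set by equilibration, which is equal or better. Step economy is probably better. Against it, C3a is fixed in the photocycloaddition and cannot be corrected. Its configuration relative to the remote C7 centre depends on facial selectivity of an excited enone, which is hard to predict. The alkene geometry may be lost in a triplet biradical. The C5 ketone must later be reduced to the α alcohol, and the C1 ketone must be turned into the C1=C2 alkene regioselectively. The chosen plan is longer but derives every stereocentre from one purchased stereocentre through ground-state steps with predictable chair control.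

Key step: step 7

Remarks on the chemistry:
- Locants follow hydroazulene numbering (C1, C2, C3, C3a, C4, C5, C6, C7, C8, C8a) for every intermediate, the cyclohexanes included. β is the face of the C4 isopropyl group and α the opposite face.
- Assumption: 1, 2, 11 (as its THF solution) and 21 are purchased.
- The configurations of the rearrangement substrate and product were checked against the target and need no change: the (S)-enone gives the required C5 centre, the axial ethynyl group is cis to the side chain, and the C2 methoxy group is α.
- The rearrangement substrate carries the C7 silyloxy group from the outset, so that C7 is set on a chair (step 4) and not on a flexible seven-membered dienolate. The same group lowers the migratory aptitude of C7 in step 7 and screens the β face in step 8.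
- Ethynylmagnesium bromide is used so that no C-silyl group has to be removed. A thiocarbonylimidazolide replaces a xanthate so that no alkoxide is formed next to the C7 silyl ether. The phenol stays acetylated until the last step.

## Steps

Step 1
Reactants: 1 (S)-4-(tert-butyldimethylsilyloxy)cyclohex-2-en-1-one; 2 3-bromo-2-methoxyprop-1-ene
Product: 4 2-(2-methoxyprop-2-enyl)-3-isopropyl-4-(tert-butyldimethylsilyloxy)cyclohexanone (ketone = C8; C3a side chain α; C4 isopropyl β; C5 silyloxy α), via chloromagnesium enolate 3 (not isolated)
Conditions: i-PrMgCl, CuBr·SMe2 (10 mol%), THF, −78 °C; then 2, DMPU, −78 → 0 °C; Et3N-buffered work-up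
Reagents that add atoms: isopropylmagnesium chloride, CC(C)[Mg]Cl; 3-bromo-2-methoxyprop-1-ene (2), COC(=C)CBr
Why: CuBr·SMe2-catalysed conjugate addition of the Grignard reagent should occur anti to the C5 silyloxy group, and the enolate should be C-allylated by the reactive allylic bromide anti to the new isopropyl group (tandem conjugate addition–enolate alkylation). C4 and C3a are thus set trans,trans to C5.

Step 2
Reactants: 4 2-(2-methoxyprop-2-enyl)-3-isopropyl-4-(tert-butyldimethylsilyloxy)cyclohexanone
Product: 5 2-(2,2-dimethoxypropyl)-3-isopropyl-4-(tert-butyldimethylsilyloxy)cyclohexanone (configuration as in 4)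
Conditions: PPTS (cat.), MeOH, 0 °C
Reagents that add atoms: methanol, CO
Why: Acid-catalysed Markovnikov addition of methanol to the enol ether should give the dimethyl ketal (enol ether to ketal); the hindered ring ketone and the secondary silyl ether should survive this buffered acid.

Step 3
Reactants: 5 2-(2,2-dimethoxypropyl)-3-isopropyl-4-(tert-butyldimethylsilyloxy)cyclohexanone
Product: 8 2-(2,2-dimethoxypropyl)-3-isopropyl-4-(tert-butyldimethylsilyloxy)-6-methylcyclohexanone with all four substituents equatorial (C7 methyl α), via lithium enolate 6 (not isolated), via axial methyl epimer 7 (not isolated)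
Conditions: LiN(i-Pr)2, THF, −78 °C; MeI, −78 → −20 °C; then NaOMe, MeOH, 23 °C
Reagents that add atoms: iodomethane, CI
Why: Kinetic deprotonation should take the C7 methylene and not the crowded C3a methine (enolate alkylation). Base equilibration then places the C7 methyl equatorial (α), which makes the C7 hydrogen axial for the next enolisation.

Step 4
Reactants: 8 2-(2,2-dimethoxypropyl)-3-isopropyl-4-(tert-butyldimethylsilyloxy)-6-methylcyclohexanone
Product: 10 6-hydroxy-6-methyl ketone (8 with C7 hydroxyl β and axial; C7 methyl α and equatorial), via potassium enolate 9 (not isolated)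
Conditions: KN(SiMe3)2, THF, −78 → −40 °C; 2-(phenylsulfonyl)-3-phenyloxaziridine, −78 °C
Reagents that add atoms: 2-(phenylsulfonyl)-3-phenyloxaziridine, O=S(=O)(c1ccccc1)N1OC1c1ccccc1
Why: Enolisation should go toward C7, because a C3a enolate would hold its side chain in the plane against the equatorial isopropyl group (allylic strain). Oxygen transfer along the axial trajectory of the chair-like enolate should give the β hydroxyl with the methyl equatorial (Davis enolate hydroxylation).

Step 5
Reactants: 10 6-hydroxy-6-methyl ketone; 11 ethynylmagnesium bromide
Product: 12 1-ethynylcyclohexane-1,2-diol (C8 ethynyl α and axial; C8 hydroxyl β; C7 hydroxyl β; C7 methyl α; other groups as in 10)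
Conditions: 11 (4 equiv), CeCl3, THF, −78 → 0 °C
Reagents that add atoms: ethynylmagnesium bromide (11), C#C[Mg]Br
Why: The weakly basic acetylide formed with CeCl3 should add to the hindered, α-oxygenated ketone without enolisation or ketol shift (organocerium 1,2-addition). The slim nucleophile should enter axially on the α face, anti to the axial C7 oxygen, which places the ethynyl group cis to the C3a side chain.

Step 6
Reactants: 12 1-ethynylcyclohexane-1,2-diol
Product: 13 7,8-bis(triethylsilyl) ether of 12
Conditions: Et3SiOTf (excess), 2,6-lutidine, CH2Cl2, −78 → 0 °C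
Reagents that add atoms: triethylsilyl trifluoromethanesulfonate, CC[Si](CC)(CC)OS(=O)(=O)C(F)(F)F
Why: The silyl triflate should silylate both tertiary hydroxyls (silyl ether formation); the hindered pyridine base leaves the ketone-derived ketal and the terminal alkyne alone at low temperature.

Step 7
Reactants: 13 7,8-bis(triethylsilyl) ether
Product: 14 2α-methoxy-2β,7α-dimethyl-4β-isopropyl-5α-(tert-butyldimethylsilyloxy)-7β-(triethylsilyloxy)-3,3a,4,5,6,7-hexahydroazulen-8(2H)-one (C8a=C1; H3a β)
Conditions: SnCl4 (1.5 equiv), CH2Cl2, −78 → −23 °C; then Et3N, NaHCO3 (aq)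
Reagents that add atoms: none
Why: SnCl4 ionises the dimethyl ketal to a tertiary oxocarbenium ion at C2, the only group of 13 that ionises readily at −78 °C. The axial ethynyl group on C8 and the equatorial side chain on C3a are cis, so the terminal alkyne carbon C1 reaches C2 through a chair-like six-membered array (6-endo-dig Prins closure, bond C1–C2), and attack through the terminus places the developing charge on the more substituted carbon C8a. That charge is quenched as it forms by a pinacol-type 1,2-shift of the ring bond C3a–C8, which lies antiperiplanar to the vacant orbital at C8a, and the silyloxy carbon C8 becomes the ketone with loss of its triethylsilyl group. The five-membered ring therefore arises by contraction of the six-membered Prins ring (bonds C1–C2 and C3a–C8a), and the seven-membered ring by one-carbon enlargement of the cyclohexane. The closest known reaction type is the Prins cyclization–pinacol rearrangement used for ring-enlarging cyclopentane annulation, here in its alkyne-terminated form that gives a cyclopentene. C3a migrates with retention, so its trans relation to C4 from step 1 becomes the C3a configuration of the bicycle; the only new stereocentre, C2, is set by the chair array with the methyl group pseudo-equatorial and the methoxy group pseudo-axial (α), and it becomes trigonal again in step 8. The selectivity needed is migration of C3a and not of C7, which is secured by the alignment of the C3a–C8 bond in the bicyclic transition state and by the electron-withdrawing silyloxy group on C7. The silyl ethers at C5 and C7 should be spectators at this temperature.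

Step 8
Reactants: 14 methoxy enone
Product: 16 2,7α-dimethyl-4β-isopropyl-5α-(tert-butyldimethylsilyloxy)-7β-(triethylsilyloxy)-3a,4,5,6,7,8a-hexahydroazulen-8(3H)-one (C1=C2; H3a β; H8a α; trans-fused), via samarium dienolate 15 (not isolated)
Conditions: SmI2 (2.1 equiv, added until the blue colour just persists), MeOH (4 equiv), THF, −78 °C; pH 7 buffer
Reagents that add atoms: none
Why: Two-electron reduction of the enone places carbanion character on C1, which expels the neighbouring methoxide to give the dienolate (vinylogous reductive elimination of a γ-alkoxy enone). Kinetic protonation occurs at the α-carbon C8a and should come from the α face, anti to the pseudo-axial H3a and away from the pseudo-axial C7 silyloxy group that screens the β face, which gives the trans fusion. The limited charge of reductant and the low temperature are meant to spare the C7–O bond once the ketone is unmasked.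

Step 9
Reactants: 16 β,γ-unsaturated ketone
Product: 17 the 8β-alcohol of 16
Conditions: i-Bu2AlH, CH2Cl2, −78 °C; aqueous potassium sodium tartrate
Reagents that add atoms: none
Why: Hydride 1,2-reduction at low temperature without free base should leave C8a and the alkene position untouched and should not induce silyl migration from the C7 oxygen. The β-alcohol is expected from attack anti to the C7 silyloxy group, but the C8 configuration is of no consequence.

Step 10
Reactants: 17 8β-alcohol
Product: 18 O-(C8) 1H-imidazole-1-carbothioate of 17
Conditions: 1,1'-thiocarbonyldiimidazole, DMAP, toluene, 80 °C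
Reagents that add atoms: 1,1'-thiocarbonyldiimidazole, S=C(n1ccnc1)n1ccnc1
Why: Neutral thioacylation of the secondary alcohol gives the Barton–McCombie substrate without forming an alkoxide next to the C7 silyl ether.

Step 11
Reactants: 18 imidazole-1-carbothioate
Product: 19 2,7α-dimethyl-4β-isopropyl-5α-(tert-butyldimethylsilyloxy)-7β-(triethylsilyloxy)-3,3a,4,5,6,7,8,8a-octahydroazulene (C1=C2; trans-fused)
Conditions: Bu3SnH (5 equiv, 0.5 M), AIBN (cat.), toluene, 100 °C
Reagents that add atoms: none
Why: Barton–McCombie deoxygenation: the stannyl radical adds to sulfur, β-scission gives the secondary C8 radical, and hydrogen transfer from Bu3SnH at high concentration should reduce this homoallylic radical before it can add to the C1=C2 bond.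

Step 12
Reactants: 19 bis-silyl ether
Product: 20 2,7α-dimethyl-4β-isopropyl-3,3a,4,5,6,7,8,8a-octahydroazulene-5α,7β-diol (C1=C2; trans-fused)
Conditions: Bu4NF, THF, 23 → 50 °C
Reagents that add atoms: none
Why: Fluoride should cleave both the secondary tert-butyldimethylsilyl and the tertiary triethylsilyl ether (desilylation); the alkene is the only other functional group.

Step 13
Reactants: 20 diol; 21 4-acetoxybenzoic acid
Product: 22 5-O-(4-acetoxybenzoyl) ester of 20
Conditions: EDC·HCl, DMAP, CH2Cl2, 23 °C
Reagents that add atoms: 4-acetoxybenzoic acid (21), CC(=O)Oc1ccc(cc1)C(O)=O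
Why: Carbodiimide/DMAP (Steglich) esterification should acylate only the secondary C5 hydroxyl; the tertiary C7 hydroxyl is inert under these conditions and the phenol stays masked as its acetate.

Step 14
Reactants: 22 5-O-(4-acetoxybenzoyl) ester
Product: 23 1β,2β-epoxide of 22 (C2 methyl α)
Conditions: VO(acac)2 (5 mol%), t-BuOOH, CH2Cl2, 0 → 23 °C
Reagents that add atoms: tert-butyl hydroperoxide, CC(C)(C)OO
Why: The alkoxide formed from VO(acac)2 and the bishomoallylic C7 hydroxyl should deliver the peroxide oxygen to the β face of the C1=C2 bond, the face that carries this hydroxyl (hydroxyl-directed epoxidation). An undirected reagent would prefer the α face, away from C8. The syn epoxy alcohol cannot open itself by backside attack.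

Step 15
Reactants: 23 epoxy acetate
Product: 24 target: 1β,2β-epoxy-2α,7α-dimethyl-4β-isopropyl-5α-(4-hydroxybenzoyloxy)decahydroazulen-7β-ol (H3a β; H8a α)
Conditions: K2CO3 (0.2 equiv), MeOH, 0 °C; then NH4Cl (aq)
Reagents that add atoms: none
Why: Methanolysis of the aryl acetate (transesterification) should be far faster than that of the hindered secondary benzoate, which is deactivated further once the phenoxide forms; the trisubstituted epoxide and the tertiary alcohol tolerate this weak base.

## Compound list

1 | (S)-4-(tert-butyldimethylsilyloxy)cyclohex-2-en-1-one | O=C1C=C[C@@H](O[Si](C)(C)C(C)(C)C)CC1 | starting material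
2 | 3-bromo-2-methoxyprop-1-ene | COC(=C)CBr | starting material
3 | chloromagnesium C3a=C8 enolate of trans-3-isopropyl-4-(tert-butyldimethylsilyloxy)cyclohexanone (formed in the flask) | CC(C)[C@H]1C=C(O[Mg]Cl)CC[C@@H]1O[Si](C)(C)C(C)(C)C | intermediate
4 | 2-(2-methoxyprop-2-enyl)-3-isopropyl-4-(tert-butyldimethylsilyloxy)cyclohexanone; C3a side chain α, C4 isopropyl β, C5 silyloxy α | CC(C)[C@H]1[C@H](CC(=C)OC)C(=O)CC[C@@H]1O[Si](C)(C)C(C)(C)C | intermediate
5 | 2-(2,2-dimethoxypropyl)-3-isopropyl-4-(tert-butyldimethylsilyloxy)cyclohexanone; configuration as in 4 | CC(C)[C@H]1[C@H](CC(C)(OC)OC)C(=O)CC[C@@H]1O[Si](C)(C)C(C)(C)C | intermediate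
6 | lithium C7=C8 enolate of 5 (formed in the flask) | CC(C)[C@H]1[C@H](CC(C)(OC)OC)C(O[Li])=CC[C@@H]1O[Si](C)(C)C(C)(C)C | intermediate
7 | C7 epimer of 8 with the methyl β and axial (formed in the flask) | CC(C)[C@H]1[C@H](CC(C)(OC)OC)C(=O)[C@@H](C)C[C@@H]1O[Si](C)(C)C(C)(C)C | intermediate
8 | 2-(2,2-dimethoxypropyl)-3-isopropyl-4-(tert-butyldimethylsilyloxy)-6-methylcyclohexanone; all substituents equatorial, C7 methyl α | CC(C)[C@H]1[C@H](CC(C)(OC)OC)C(=O)[C@H](C)C[C@@H]1O[Si](C)(C)C(C)(C)C | intermediate
9 | potassium C7=C8 enolate of 8 (formed in the flask) | CC(C)[C@H]1[C@H](CC(C)(OC)OC)C(O[K])=C(C)C[C@@H]1O[Si](C)(C)C(C)(C)C | intermediate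
10 | 6-hydroxy-6-methyl ketone; C7 hydroxyl β (axial), C7 methyl α | CC(C)[C@H]1[C@H](CC(C)(OC)OC)C(=O)[C@](O)(C)C[C@@H]1O[Si](C)(C)C(C)(C)C | intermediate
11 | ethynylmagnesium bromide | C#C[Mg]Br | starting material
12 | 1-ethynylcyclohexane-1,2-diol; C8 ethynyl α, C8 hydroxyl β, C7 hydroxyl β, C7 methyl α | CC(C)[C@H]1[C@H](CC(C)(OC)OC)[C@](O)(C#C)[C@](O)(C)C[C@@H]1O[Si](C)(C)C(C)(C)C | intermediate
13 | 7,8-bis(triethylsilyl) ether of 12; substrate of the ring enlargement | CC(C)[C@H]1[C@H](CC(C)(OC)OC)[C@](O[Si](CC)(CC)CC)(C#C)[C@](O[Si](CC)(CC)CC)(C)C[C@@H]1O[Si](C)(C)C(C)(C)C | intermediate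
14 | 2α-methoxy-2β,7α-dimethyl-4β-isopropyl-5α-(tert-butyldimethylsilyloxy)-7β-(triethylsilyloxy)-3,3a,4,5,6,7-hexahydroazulen-8(2H)-one; C8a=C1, H3a β | CC(C)[C@H]1[C@@H]2C[C@](C)(OC)C=C2C(=O)[C@](O[Si](CC)(CC)CC)(C)C[C@@H]1O[Si](C)(C)C(C)(C)C | intermediate
15 | samarium dienolate C8(OSmI2)=C8a–C1=C2 from 14 (formed in the flask) | CC(C)[C@H]1[C@@H]2CC(C)=CC2=C(O[Sm](I)I)[C@](O[Si](CC)(CC)CC)(C)C[C@@H]1O[Si](C)(C)C(C)(C)C | intermediate
16 | 2,7α-dimethyl-4β-isopropyl-5α-(tert-butyldimethylsilyloxy)-7β-(triethylsilyloxy)-3a,4,5,6,7,8a-hexahydroazulen-8(3H)-one; C1=C2, H3a β, H8a α | CC(C)[C@H]1[C@@H]2CC(C)=C[C@H]2C(=O)[C@](O[Si](CC)(CC)CC)(C)C[C@@H]1O[Si](C)(C)C(C)(C)C | intermediate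
17 | 8β-alcohol of 16 | CC(C)[C@H]1[C@@H]2CC(C)=C[C@H]2[C@@H](O)[C@](O[Si](CC)(CC)CC)(C)C[C@@H]1O[Si](C)(C)C(C)(C)C | intermediate
18 | O-(C8) 1H-imidazole-1-carbothioate of 17 | CC(C)[C@H]1[C@@H]2CC(C)=C[C@H]2[C@@H](OC(=S)n3ccnc3)[C@](O[Si](CC)(CC)CC)(C)C[C@@H]1O[Si](C)(C)C(C)(C)C | intermediate
19 | 2,7α-dimethyl-4β-isopropyl-5α-(tert-butyldimethylsilyloxy)-7β-(triethylsilyloxy)-3,3a,4,5,6,7,8,8a-octahydroazulene; C1=C2, trans-fused | CC(C)[C@H]1[C@@H]2CC(C)=C[C@H]2C[C@](O[Si](CC)(CC)CC)(C)C[C@@H]1O[Si](C)(C)C(C)(C)C | intermediate
20 | 2,7α-dimethyl-4β-isopropyl-3,3a,4,5,6,7,8,8a-octahydroazulene-5α,7β-diol; C1=C2, trans-fused | CC(C)[C@H]1[C@@H]2CC(C)=C[C@H]2C[C@](O)(C)C[C@@H]1O | intermediate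
21 | 4-acetoxybenzoic acid | CC(=O)Oc1ccc(cc1)C(O)=O | starting material
22 | 5-O-(4-acetoxybenzoyl) ester of 20 | CC(C)[C@H]1[C@@H]2CC(C)=C[C@H]2C[C@](O)(C)C[C@@H]1OC(=O)c1ccc(OC(C)=O)cc1 | intermediate
23 | 1β,2β-epoxide of 22 | CC(C)[C@H]1[C@@H]2C[C@@]3(C)O[C@H]3[C@H]2C[C@@](C)(O)C[C@@H]1OC(=O)c1ccc(OC(C)=O)cc1 | intermediate
24 | 1β,2β-epoxy-2α,7α-dimethyl-4β-isopropyl-5α-(4-hydroxybenzoyloxy)decahydroazulen-7β-ol (CNP0245441.1) | CC(C)[C@H]1[C@@H]2C[C@@]3(C)O[C@H]3[C@H]2C[C@@](C)(O)C[C@@H]1OC(=O)c1ccc(O)cc1 | target

## Step count and least certain steps

Total step count: 15. Longest linear sequence: 15 steps (1 → 24); 2, 11 and 21 enter as purchased building blocks.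

Step 7 (key step). The most likely failure is that the pinacol shift does not keep pace with ionisation in the crowded bis-silyloxy region. The oxocarbenium ion would then be lost by proton loss to an enol ether, or the C7 silyl ether would be cleaved by the Lewis acid. Fallback, from 8 back to 14: the ring enlargement is run on the series without the C7 oxygen, and the oxygen is introduced afterwards. Ketone 8 with 11 and CeCl3 should give the ethynyl carbinol F1. Et3SiOTf and 2,6-lutidine give its triethylsilyl ether F2, and SnCl4 gives the methoxy enone F3. In F3 the C7 hydrogen is the only enolisable one, so KN(SiMe3)2 followed by the oxaziridine of step 4 should give the α′-hydroxy enone F4, and silylation with Et3SiOTf returns to 14. The price is a less predictable face of oxygenation on the seven-membered ring.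

Step 8. Two things can go wrong: protonation of the dienolate from the β face, giving the cis fusion, and a second reductive cleavage at the C7–O bond once the saturated ketone is exposed to residual reductant. Fallback, from 14 back to 17: the reductive elimination is replaced by an addition–elimination sequence that puts C8a under thermodynamic control and uses no electron transfer at the ketone stage. Thiophenol with catalytic Et3N adds to C1 of 14 and gives the β-phenylthio ketone F5; its C8a centre, α to the ketone, equilibrates to the trans-fused isomer under the same base. i-Bu2AlH gives the phenylthio alcohol F6. Excess LiC10H8 (lithium naphthalenide) in THF at −78 °C then cleaves the C–S bond reductively, and the C1 carbanion expels the C2 methoxide to form the C1=C2 bond of 17.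

Step 4. Enolisation may go partly toward C3a, or the bulky oxaziridine may transfer oxygen from the equatorial direction. Fallback, from 5 back to 10: the C7 enolate equivalent is generated regiospecifically from an enone. The lithium enolate 6 with dimethylmethylideneammonium iodide gives the Mannich base F7. Quaternisation with MeI and elimination with NaHCO3 give the α-methylene ketone F8. Mn(dpm)3 (cat.), PhSiH3 and O2 in i-PrOH, followed by P(OEt)3, should add hydrogen to the methylene carbon and oxygen to C7 (hydration of an enone to an α-hydroxy ketone). The small oxidant O2 is expected to enter axially and give 10.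

Step 14. The C7 hydroxyl may fail to deliver oxygen across the ring, which would leave slow undirected epoxidation on the α face. Fallback, from 19 back to 23: the steric preference for the α face is used in the opposite sense through a halohydrin. N-Bromosuccinimide in aqueous THF should form the bromonium ion on the α face of 19, and water opens it at the tertiary C2 from the β face to give the bromohydrin F9; the C7 oxygen is still silylated at this stage and should not compete. K2CO3 in MeOH closes the β-epoxide F10. Bu4NF gives the epoxy diol F11, and esterification with 21 as in step 13 gives 23.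

Step 1. In the one-flask trapping of the magnesium enolate, proton transfer between enolate and product can lead to over-alkylation and regioisomers. Fallback, from 1 back to 4: the conjugate addition is run with Me3SiCl present, and the silyl enol ether F12 is isolated. MeLi in THF regenerates the enolate as its lithium salt F13, free of magnesium and copper salts, and this is alkylated with 2 at −78 → 0 °C to give 4.

## Further compounds

F1 | step 7 | 1-ethynyl-2-(2,2-dimethoxypropyl)-3-isopropyl-4-(tert-butyldimethylsilyloxy)-6-methylcyclohexanol; ethynyl α, C7 methyl α | CC(C)[C@H]1[C@H](CC(C)(OC)OC)[C@](O)(C#C)[C@H](C)C[C@@H]1O[Si](C)(C)C(C)(C)C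
F2 | step 7 | triethylsilyl ether of F1 | CC(C)[C@H]1[C@H](CC(C)(OC)OC)[C@](O[Si](CC)(CC)CC)(C#C)[C@H](C)C[C@@H]1O[Si](C)(C)C(C)(C)C
F3 | step 7 | 2α-methoxy-2β,7α-dimethyl-4β-isopropyl-5α-(tert-butyldimethylsilyloxy)-3,3a,4,5,6,7-hexahydroazulen-8(2H)-one | CC(C)[C@H]1[C@@H]2C[C@](C)(OC)C=C2C(=O)[C@H](C)C[C@@H]1O[Si](C)(C)C(C)(C)C
F4 | step 7 | 7β-hydroxy derivative of F3 | CC(C)[C@H]1[C@@H]2C[C@](C)(OC)C=C2C(=O)[C@](O)(C)C[C@@H]1O[Si](C)(C)C(C)(C)C
F5 | step 8 | 1-phenylthio-1,8a-dihydro derivative of 14; trans-fused, C1 epimers | CC(C)[C@H]1[C@@H]2C[C@](C)(OC)C(Sc3ccccc3)[C@H]2C(=O)[C@](O[Si](CC)(CC)CC)(C)C[C@@H]1O[Si](C)(C)C(C)(C)C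
F6 | step 8 | 8-alcohol of F5 | CC(C)[C@H]1[C@@H]2C[C@](C)(OC)C(Sc3ccccc3)[C@H]2[C@@H](O)[C@](O[Si](CC)(CC)CC)(C)C[C@@H]1O[Si](C)(C)C(C)(C)C
F7 | step 4 | 6-(dimethylaminomethyl) derivative of 5; C7 epimers | CC(C)[C@H]1[C@H](CC(C)(OC)OC)C(=O)C(CN(C)C)C[C@@H]1O[Si](C)(C)C(C)(C)C
F8 | step 4 | 6-methylene derivative of 5 | CC(C)[C@H]1[C@H](CC(C)(OC)OC)C(=O)C(=C)C[C@@H]1O[Si](C)(C)C(C)(C)C
F9 | step 14 | 1α-bromo-2β-hydroxy adduct of 19 | CC(C)[C@H]1[C@@H]2C[C@@](C)(O)[C@H](Br)[C@H]2C[C@](O[Si](CC)(CC)CC)(C)C[C@@H]1O[Si](C)(C)C(C)(C)C
F10 | step 14 | 1β,2β-epoxide of 19 | CC(C)[C@H]1[C@@H]2C[C@@]3(C)O[C@H]3[C@H]2C[C@](O[Si](CC)(CC)CC)(C)C[C@@H]1O[Si](C)(C)C(C)(C)C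
F11 | step 14 | 1β,2β-epoxide of 20 | CC(C)[C@H]1[C@@H]2C[C@@]3(C)O[C@H]3[C@H]2C[C@@](C)(O)C[C@@H]1O
F12 | step 1 | trimethylsilyl C3a=C8 enol ether of trans-3-isopropyl-4-(tert-butyldimethylsilyloxy)cyclohexanone | CC(C)[C@H]1C=C(O[Si](C)(C)C)CC[C@@H]1O[Si](C)(C)C(C)(C)C
F13 | step 1 | lithium C3a=C8 enolate of the same ketone | CC(C)[C@H]1C=C(O[Li])CC[C@@H]1O[Si](C)(C)C(C)(C)C
A1 | alternative 1 | 5α-hydroxy-2-methyl-4β-isopropyl-7-methylene-3a,4,5,6,7,8-hexahydroazulen-1(8aH)-one; trans-fused | CC(C)[C@H]1[C@@H]2C=C(C)C(=O)[C@H]2CC(=C)C[C@@H]1O
A2 | alternative 1 | 3-methyl-2-[trans-3-methyl-4-oxo-5-(2-methylprop-2-enyl)cyclopent-2-enyl]butanal | CC(C)[C@H](C=O)[C@@H]1C=C(C)C(=O)[C@H]1CC(C)=C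
A3 | alternative 2 | 2,7α-dimethyl-4β-isopropyl-5α-(tert-butyldimethylsilyloxy)-7β-(triethylsilyloxy)-3a,4,5,6,7,8-hexahydroazulen-1(8aH)-one; trans-fused | CC(C)[C@H]1[C@@H]2C=C(C)C(=O)[C@H]2C[C@@](C)(O[Si](CC)(CC)CC)C[C@@H]1O[Si](C)(C)C(C)(C)C
A4 | alternative 2 | (E)-2-methyl-3-(trimethylsilyl)propenoyl cycloheptene with C4 isopropyl, C5 and C7 silyloxy groups | CC(C)[C@H]1C=C(C(=O)/C(C)=C/[Si](C)(C)C)C[C@@](C)(O[Si](CC)(CC)CC)C[C@@H]1O[Si](C)(C)C(C)(C)C
A5 | alternative 3 | 2,7α-dimethyl-4β-isopropyl-7β-(methoxymethoxy)octahydroazulene-1,5-dione; trans-fused | CC(C)[C@H]1[C@@H]2C[C@H](C)C(=O)[C@H]2C[C@@](C)(OCOC)CC1=O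
A6 | alternative 3 | 2-[(E)-2,6-dimethylhept-4-enoyl]-4-methyl-4-(methoxymethoxy)cyclopent-1-enyl acetate | CC(C)/C=C/C[C@H](C)C(=O)C1=C(OC(C)=O)C[C@](C)(OCOC)C1
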